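Remark on the chemistry: 26 has no stereocentre and no stereogenic double bond, so no step has to control configuration and every SMILES below is complete as written.

## Structural features

The target 26 is a diaryl ether: two benzene rings joined through a single oxygen, with no further ring. Ring A is a methyl benzoate whose ester carbon C1 lies between two oxygen-bearing carbons, C2 with a 3-methylbut-2-enyl (prenyl) ether and C6 with the bridging aryloxy oxygen, and it has a methyl group at C4. Ring B carries the bridging oxygen at C1', a hydroxymethyl group at C2', a methoxy group at C4' and a second prenyl ether at C6'. With no stereochemistry present, the whole problem is regiochemical, together with telling five oxygen functions apart. The fragile parts are the two allylic aryl ethers (acid-labile, prone to ene and Claisen chemistry), the free benzylic alcohol, and the pairing of the ring A ester with a ring B oxygen ortho to the bridge, which at the free-phenol stage could close a seven-membered lactone. The real difficulty is the C6–O–C1' link, because the oxygen sits between an ortho ester on ring A and two ortho substituents on ring B, a poor setting for substitution or cross-coupling at an aromatic carbon. The key step uses the contiguous triad C2(O)–C1(C=O)–C6(O) of ring A: an aryne across C1 and C6, polarised by the oxygen on C2, takes up the ring B phenoxide at C6 and 17 at C1 in one operation.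

## Logic of the disconnections

26 to 24 and 25. The two allylic O–CH2 bonds (on the C2 oxygen of ring A and the C6' oxygen of ring B) are cut. These ethers would survive neither the acid used for unmasking nor the neighbourhood of an aryne, so they are made last. Both phenols then become one kind of handle. The forward step must alkylate two phenols, leave the primary benzylic hydroxyl alone, and alkylate the ring B phenoxide faster than it can attack the ester across the bridge.

24 to 23. The two aryl O–CH2OMe acetal bonds and the CH2O–Si bond are cut. Three protecting groups then cost a single step. The demand is an acid treatment that removes both acetals and the silyl ether while the ester, the diaryl ether and the benzylic C–O bond stay intact.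

23 to 22. The ester O–CH3 bond is cut. The free acid is what a carboxylation delivers, and it can be purified by extraction into base. The acyl carbon lies between two ortho substituents, so the forward step must form the ester by alkylation at carboxylate oxygen and not by addition to the carbonyl.

22 to 10, 16 and 17. The C6–O bond of the diaryl ether and the C1–CO2H bond are cut together, on neighbouring carbons, which uncovers 19 as the reactive intermediate. The tetrasubstituted ring A with its hindered ether falls apart into a stable trisubstituted silyl triflate, a phenol and a one-carbon gas, and the route becomes convergent. The demands are that 18 adds at the carbon of 19 remote from the acetal oxygen and that 20 meets 17 before it meets a proton. For that reason both partners carry acetal and silyl ethers only, the phenoxide is preformed and dried, and the medium is an ether solvent without acidic C–H bonds.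

10 to 8. The O–SO2CF3 bond is cut and the oxygen goes back to a carbamate, the group that placed silicon on the ring. Carbamate removal must use a mild base that leaves the C–Si bond and the acetal alone, so that 9 can be sulfonylated in the same flask.

8 to 5. The C–Si bond between the two oxygen substituents is cut. That carbon lies between two lithium-coordinating groups and is the most acidic site of the ring. The forward metalation needs the N–H masked and a low temperature, so that the carbamoyl group does not migrate to carbon.

5 to 4. The O–C(=O)N bond is cut, which leaves a simple phenol. The forward step is the addition of that phenol to an isocyanate and has no selectivity issue.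

4 to 3 and 2. One aryl O–CH2 acetal bond is cut, which leads back to a symmetrical diol. The forward step has to stop at mono-alkylation. This is a statistical problem, accepted at the first step of this branch on a cheap material because 3 and the bis-ether can be separated and recycled.

16 to 15. The CH2O–Si bond is cut. The forward silylation must choose the primary benzylic hydroxyl over the di-ortho-substituted phenol.

15 to 14. The C2'–CH2OH carbon–carbon bond is cut. In 14 the position para to the phenol and one ortho position are blocked, so only the wanted carbon can react with a one-carbon electrophile. The forward step must stop after one addition and avoid condensation to a diarylmethane. Direct hydroxymethylation saves one step over formylation followed by reduction.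

14 to 12. The C1'–O bond is traded for a C1'–CHO bond. The aldehyde carbon of the precursor marks the position of the future bridging oxygen and keeps it distinct from the neighbouring, already protected oxygen. The forward oxidation needs the electron-rich aryl group to migrate in preference to hydride.

12 to 11 and 2. The aryl O–CH2 acetal bond is cut, which leaves a commercial hydroxy aldehyde. The forward alkylation has to overcome the hydrogen bond between the phenol and the aldehyde.

2 to 1. The C–Cl bond is cut, which leads back to a harmless, cheap acetal. The alkylating agent needed in both branches is volatile and carcinogenic, so it is made once in solution from 1 and never handled neat. The forward exchange with an acid chloride must go to completion, so that a measured volume of the solution delivers a known amount of 2 to each branch.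

## Other disconnections considered

Alternative 1: The cut runs through ring A itself. Bonds C1–C2 and C5–C6 are broken, so that C1 and C6 come from the alkyne carbons of methyl 3-{2-[(tert-butyldimethylsilyloxy)methyl]-4-methoxy-6-(3-methylbut-2-en-1-yloxy)phenoxy}prop-2-ynoate A1, and C2 to C5 with the C4 methyl come from 3-methyl-1,1-bis(trimethylsilyloxy)buta-1,3-diene A2. In the forward direction a [4+2] cycloaddition followed by loss of one silyloxy group would aromatise the adduct to the salicylate A3, methyl 2-hydroxy-4-methyl-6-aryloxybenzoate with silyl-protected, already prenylated ring B.
- In its favour: the polarity is matched (the CH2 terminus of A2 to the β-carbon of the ynoate, the acetal carbon to the α-carbon), so the 1,2,6 pattern of ring A is dictated by the components, and aromatisation is irreversible.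
- Where it is better than the chosen plan: the ring A phenol of A3 emerges free and already distinct from the ring B oxygen. No acetal protection and no final acid treatment are needed, and the end-game is one alkylation and one desilylation against three steps. The key step also belongs to an established class of thermal pericyclic reactions, so it carries less novelty risk.
- Where it is equal: the hindered ether bond is made at an sp carbon before ring A exists, which sidesteps substitution at a crowded arene just as the aryne does.
- Against it: A1 is an ynol ether conjugated with an ester. It is a weak dienophile, is easily hydrated, and has to be assembled on a di-ortho-substituted phenol in several steps with strong base next to a prenyl ether. A2 is hydrolytically labile, and ketene acetals tend to give [2+2] or conjugate addition with ynoates. The heating that a deactivated dienophile needs invites Claisen rearrangement of the prenyl aryl ether.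
- Step economy: the steps saved at the end are likely to be spent on A1. The chosen plan is preferred because its three components are stable, storable or gaseous.

Alternative 2: Bonds C1–C2 and C3–C4 of ring A are cut. C1, C6, C5 and C4 come from the diene of methyl 4-[2-(benzyloxy)-6-formyl-4-methoxyphenoxy]-6-methyl-2-oxo-2H-pyran-3-carboxylate A4, and C2 and C3 come from 1,1-dimethoxyethene A5. An inverse-demand [4+2] cycloaddition, decarboxylation of the bridged adduct and loss of one alkoxy group would give methyl 2-[2-(benzyloxy)-6-formyl-4-methoxyphenoxy]-6-methoxy-4-methylbenzoate A6.
- In its favour: the C–O bond to ring B would be made by addition–elimination at C4 of a pyrone carrying a leaving group there. This is a vinylogous acyl substitution that tolerates hindered phenoxides, and on this bond the alternative is at least the equal of the aryne addition.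
- Where it is better than the chosen plan: the ester at C3 of the pyrone fixes the orientation of A5, extrusion of the bridge makes the step irreversible, and the reaction type is well established, so on mechanistic precedent it scores higher.
- Against it: the 4-aryloxy donor and the 6-methyl group both lower the reactivity of A4 toward A5, the first electronically and the second at the very terminus where the nucleophilic CH2 must bond. A5 is moisture-sensitive, and the formyl group of A4 is a competing electrophile for it.
- Structure: A6 carries the wrong substituents. A methyl ether at C2 must be cleaved selectively beside a second aryl methyl ether, and the benzyl ether and aldehyde of ring B need debenzylation and reduction before two alkylations with 25.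
- Step economy: about four or five steps after the key step against three, which makes this alternative clearly worse.

Alternative 3: Only the C1–carbonyl bond is cut. The precursor is the aryl methyl carbonate A7, 3-{2-[(tert-butyldimethylsilyloxy)methyl]-4-methoxy-6-(3-methylbut-2-en-1-yloxy)phenoxy}-5-methylphenyl methyl carbonate. A lithium amide base would remove the C1 proton between the carbonate oxygen and the aryloxy oxygen, the methoxycarbonyl group would shift from oxygen to C1 (anionic ortho-Fries rearrangement), and the phenoxide would be alkylated by 25 in the same flask to give A8, the tert-butyldimethylsilyl ether of 26.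
- Where it is better than the chosen plan: the ester carbon arrives as the phenol's own protecting group, no gas is handled, the metalation site is doubly activated, and A8 is one desilylation from 26, the shortest end-game of all the plans.
- Where it is equal or better on precedent: the rearrangement is an established reaction type, although far better behaved for carbamates and bulky carbonates than for a methyl carbonate.
- Against it: a methyl carbonate is an electrophile toward the amide base and toward the aryllithium of a second molecule. The allylic O–CH2 of the prenyl ether, the ring B C–H between two oxygens and the benzylic methyl are competing acidic sites. The chelated lithium salicylate phenoxide is a sluggish nucleophile toward 25.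
- Structure: the hindered diaryl ether must already exist in A7. The alternative therefore postpones the central difficulty and does not solve it, leaving it to a coupling of two ortho-substituted partners.
- Step economy: better after the key step, but worse overall once the synthesis of A7 is counted.

Key step: step 10

## Route

Step 1
Reactants: 1 dimethoxymethane
Product: 2 chloromethyl methyl ether (toluene stock solution, not concentrated)
Conditions: AcCl (1.0 equiv), ZnBr2 (cat.), toluene, rt
Reagents that add atoms: acetyl chloride, CC(=O)Cl
Why: ZnBr2-catalysed exchange between the acetal and the acid chloride should give the chloromethyl ether and methyl acetate cleanly, without bis(chloromethyl) ether; one batch is kept in solution and measured out by volume for steps 2 and 6, so the reagent is never handled neat.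

Step 2
Reactants: 3 orcinol (5-methylbenzene-1,3-diol); 2 chloromethyl methyl ether
Product: 4 3-(methoxymethoxy)-5-methylphenol
Conditions: 2 (1.0 equiv, toluene solution from step 1), iPr2NEt, THF, 0 °C → rt; aq. NH4Cl quench
Reagents that add atoms: none
Why: Williamson-type O-alkylation of the symmetrical diol with one equivalent of 2 should give the mono-ether as the main component of a statistical mixture from which 3 and the bis-ether are separated; the methyl acetate carried in the solution is inert to the amine base.

Step 3
Reactants: 4 3-(methoxymethoxy)-5-methylphenol
Product: 5 3-(methoxymethoxy)-5-methylphenyl N-(propan-2-yl)carbamate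
Conditions: iPrNCO, Et3N (cat.), CH2Cl2, rt
Reagents that add atoms: isopropyl isocyanate, CC(C)N=C=O
Why: Base-catalysed addition of the phenol to the isocyanate (carbamoylation) installs a strong ortho-directing group that can later be removed under mild base.

Step 4
Reactants: 5 3-(methoxymethoxy)-5-methylphenyl N-(propan-2-yl)carbamate
Product: 8 3-(methoxymethoxy)-5-methyl-2-(trimethylsilyl)phenyl N-(propan-2-yl)carbamate, via N-silyl carbamate 6 (not isolated), via C-silylated N-silyl carbamate 7 (not isolated)
Conditions: TBSOTf, TMEDA, Et2O, 0 °C → rt; n-BuLi, TMEDA, −78 °C; TMSCl, −78 °C → rt; cold aq. NaHSO4, brief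
Reagents that add atoms: chlorotrimethylsilane, C[Si](C)(C)Cl
Why: Directed ortho-metalation: with the N–H masked in the flask as its N-silyl derivative, n-BuLi/TMEDA should remove the ring proton between the carbamate and the methoxymethoxy group, both of which coordinate lithium, and TMSCl traps the aryllithium; the short cold acidic wash takes silicon off nitrogen only.

Step 5
Reactants: 8 3-(methoxymethoxy)-5-methyl-2-(trimethylsilyl)phenyl N-(propan-2-yl)carbamate
Product: 10 3-(methoxymethoxy)-5-methyl-2-(trimethylsilyl)phenyl trifluoromethanesulfonate, via 3-(methoxymethoxy)-5-methyl-2-(trimethylsilyl)phenol 9 (not isolated)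
Conditions: DBU, Et2NH, MeCN, 40 °C; then PhNTf2, rt
Reagents that add atoms: N-phenylbis(trifluoromethanesulfonimide), O=S(=O)(N(c1ccccc1)S(=O)(=O)C(F)(F)F)C(F)(F)F
Why: E1cB cleavage of the secondary carbamate gives the phenoxide and an isocyanate that diethylamine scavenges as a urea, and the phenoxide is O-sulfonylated in the same flask; the C–Si bond and the acetal are inert to amine bases.

Step 6
Reactants: 11 2-hydroxy-4-methoxybenzaldehyde; 2 chloromethyl methyl ether
Product: 12 4-methoxy-2-(methoxymethoxy)benzaldehyde
Conditions: 2 (1.3 equiv, toluene solution from step 1), iPr2NEt, CH2Cl2, 0 °C → rt; aq. NH4Cl quench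
Reagents that add atoms: none
Why: Williamson-type O-alkylation of the phenol with the chloromethyl ether solution; the amine base breaks the hydrogen bond to the aldehyde, and there is only one hydroxyl to alkylate.

Step 7
Reactants: 12 4-methoxy-2-(methoxymethoxy)benzaldehyde
Product: 14 4-methoxy-2-(methoxymethoxy)phenol, via 4-methoxy-2-(methoxymethoxy)phenyl formate 13 (not isolated)
Conditions: mCPBA, CH2Cl2, 0 °C → rt; then K2CO3, MeOH, rt
Reagents that add atoms: 3-chloroperoxybenzoic acid, O=C(OO)c1cccc(Cl)c1
Why: Dakin-type Baeyer–Villiger oxidation: the aryl group, made electron-rich by its ortho and para oxygens, migrates in preference to hydride to give the aryl formate, which mild methanolysis cleaves to the phenol without touching the acetal.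

Step 8
Reactants: 14 4-methoxy-2-(methoxymethoxy)phenol
Product: 15 2-(hydroxymethyl)-4-methoxy-6-(methoxymethoxy)phenol
Conditions: 37 % aq. CH2O, NaOH, H2O–THF, N2, rt; then AcOH to pH 7
Reagents that add atoms: formaldehyde, C=O
Why: Lederer–Manasse hydroxymethylation: the phenoxide attacks formaldehyde through the only open position ortho to its oxygen, since the para carbon carries the methoxy group and the other ortho carbon the acetal, so a single regioisomer and a single addition are expected at room temperature.

Step 9
Reactants: 15 2-(hydroxymethyl)-4-methoxy-6-(methoxymethoxy)phenol
Product: 16 2-[(tert-butyldimethylsilyloxy)methyl]-4-methoxy-6-(methoxymethoxy)phenol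
Conditions: TBSCl (1.05 equiv), imidazole, CH2Cl2, 0 °C
Reagents that add atoms: tert-butyldimethylsilyl chloride, CC(C)(C)[Si](C)(C)Cl
Why: Chemoselective silylation: the unhindered primary benzylic hydroxyl should react with the bulky silyl chloride well before the phenol, which is flanked by two ortho substituents and is hydrogen-bonded.

Step 10
Reactants: 16 2-[(tert-butyldimethylsilyloxy)methyl]-4-methoxy-6-(methoxymethoxy)phenol; 10 3-(methoxymethoxy)-5-methyl-2-(trimethylsilyl)phenyl trifluoromethanesulfonate; 17 carbon dioxide
Product: 22 2-{2-[(tert-butyldimethylsilyloxy)methyl]-4-methoxy-6-(methoxymethoxy)phenoxy}-6-(methoxymethoxy)-4-methylbenzoic acid, via potassium phenoxide 18 (not isolated), via 3-(methoxymethoxy)-5-methylbenzyne 19 (not isolated), via arylpotassium 20 (not isolated), via potassium carboxylate 21 (not isolated)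
Conditions: 16 (1.5 equiv), KOtBu, THF, rt, then evaporation with toluene; KF, 18-crown-6, THF, 17 (1 atm), 0 °C; 10 added slowly, 0 °C → rt; cold aq. KHSO4 to pH 3
Reagents that add atoms: none
Why: Proposed new method: fluoride attacks silicon in 10 and triflate leaves to give aryne 19, the dry phenoxide 18 adds through oxygen to the aryne carbon that becomes C6, and the aryl anion 20, flanked by two oxygens and chelated by the acetal, is carboxylated at C1 by dissolved 17 to 21, which the cold acid wash converts into 22. The closest known reaction types are the fluoride-induced three-component coupling of arynes with amines and carbon dioxide to anthranilic acids and the two-component O-arylation of phenols by ortho-silylaryl triflates; what is new is the pairing of an oxygen anion and 17 on the same aryne. No ring is closed and no stereocentre is formed. The selectivity needed is regiochemical (oxygen to C6, carbon to C1) and it is secured by the inductively withdrawing oxygen on C2, which distorts 19 so that the nucleophile enters at the distal carbon and the charge develops next to the substituent, with sterics pointing the same way. Carboxylation is kept ahead of protonation by design: 18 is preformed and stripped of tert-butanol, THF replaces an acidic nitrile solvent, and neither partner carries an O–H group or an allyl ether. The adduct of 18 with 17 (an aryl carbonate salt) forms reversibly and should be a far weaker nucleophile than the free phenoxide it equilibrates with, as the carbamate salts are in the amine precedent. Slow addition of 10 to an excess of 18 keeps 19 from meeting 20 or 21, and 22 is separated from neutral by-products by extraction into aqueous NaHCO3.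

Step 11
Reactants: 22 2-{2-[(tert-butyldimethylsilyloxy)methyl]-4-methoxy-6-(methoxymethoxy)phenoxy}-6-(methoxymethoxy)-4-methylbenzoic acid
Product: 23 methyl 2-{2-[(tert-butyldimethylsilyloxy)methyl]-4-methoxy-6-(methoxymethoxy)phenoxy}-6-(methoxymethoxy)-4-methylbenzoate
Conditions: MeI, K2CO3, DMF, rt
Reagents that add atoms: iodomethane, CI
Why: SN2 alkylation of the carboxylate at oxygen needs no attack at the acyl carbon between two ortho substituents, where Fischer esterification would fail; acetals and the silyl ether are stable to the weak base.

Step 12
Reactants: 23 methyl 2-{2-[(tert-butyldimethylsilyloxy)methyl]-4-methoxy-6-(methoxymethoxy)phenoxy}-6-(methoxymethoxy)-4-methylbenzoate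
Product: 24 methyl 2-hydroxy-6-[2-hydroxy-6-(hydroxymethyl)-4-methoxyphenoxy]-4-methylbenzoate
Conditions: HCl (1.25 M in MeOH), rt → 40 °C
Reagents that add atoms: none
Why: Acid-catalysed acetal exchange removes both methoxymethyl groups as the dimethyl acetal of formaldehyde and solvolyses the primary silyl ether in the same operation; methanol as solvent keeps the ester as the methyl ester and would reopen any lactone formed across the bridge, and the benzylic cation is poorly stabilised (its only ortho donor is the twisted diaryl ether oxygen), so the alcohol should persist.

Step 13
Reactants: 24 methyl 2-hydroxy-6-[2-hydroxy-6-(hydroxymethyl)-4-methoxyphenoxy]-4-methylbenzoate; 25 prenyl bromide (1-bromo-3-methylbut-2-ene)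
Product: 26 methyl 2-[2-(hydroxymethyl)-4-methoxy-6-(3-methylbut-2-en-1-yloxy)phenoxy]-4-methyl-6-(3-methylbut-2-en-1-yloxy)benzoate
Conditions: 25 (2.5 equiv), K2CO3, acetone, 45 °C
Reagents that add atoms: none
Why: Williamson etherification: K2CO3 deprotonates the two phenols but not the much less acidic benzylic alcohol, and each phenoxide displaces bromide at the primary allylic carbon by SN2; the excess of 25 should consume the ring B phenoxide before it can attack the hindered ester.

## Compound list

1 | dimethoxymethane | COCOC | starting material
2 | chloromethyl methyl ether (toluene stock solution, never concentrated) | COCCl | intermediate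
3 | orcinol (5-methylbenzene-1,3-diol) | Cc1cc(O)cc(O)c1 | starting material
4 | 3-(methoxymethoxy)-5-methylphenol | COCOc1cc(C)cc(O)c1 | intermediate
5 | 3-(methoxymethoxy)-5-methylphenyl N-(propan-2-yl)carbamate | COCOc1cc(C)cc(OC(=O)NC(C)C)c1 | intermediate
6 | 3-(methoxymethoxy)-5-methylphenyl N-[tert-butyl(dimethyl)silyl]-N-(propan-2-yl)carbamate (not isolated) | COCOc1cc(C)cc(OC(=O)N(C(C)C)[Si](C)(C)C(C)(C)C)c1 | intermediate
7 | 3-(methoxymethoxy)-5-methyl-2-(trimethylsilyl)phenyl N-[tert-butyl(dimethyl)silyl]-N-(propan-2-yl)carbamate (not isolated) | COCOc1cc(C)cc(OC(=O)N(C(C)C)[Si](C)(C)C(C)(C)C)c1[Si](C)(C)C | intermediate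
8 | 3-(methoxymethoxy)-5-methyl-2-(trimethylsilyl)phenyl N-(propan-2-yl)carbamate | COCOc1cc(C)cc(OC(=O)NC(C)C)c1[Si](C)(C)C | intermediate
9 | 3-(methoxymethoxy)-5-methyl-2-(trimethylsilyl)phenol (present as its amidinium phenoxide, not isolated) | COCOc1cc(C)cc(O)c1[Si](C)(C)C | intermediate
10 | 3-(methoxymethoxy)-5-methyl-2-(trimethylsilyl)phenyl trifluoromethanesulfonate | COCOc1cc(C)cc(OS(=O)(=O)C(F)(F)F)c1[Si](C)(C)C | intermediate
11 | 2-hydroxy-4-methoxybenzaldehyde | COc1ccc(C=O)c(O)c1 | starting material
12 | 4-methoxy-2-(methoxymethoxy)benzaldehyde | COCOc1cc(OC)ccc1C=O | intermediate
13 | 4-methoxy-2-(methoxymethoxy)phenyl formate (not isolated) | COCOc1cc(OC)ccc1OC=O | intermediate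
14 | 4-methoxy-2-(methoxymethoxy)phenol | COCOc1cc(OC)ccc1O | intermediate
15 | 2-(hydroxymethyl)-4-methoxy-6-(methoxymethoxy)phenol | COCOc1cc(OC)cc(CO)c1O | intermediate
16 | 2-[(tert-butyldimethylsilyloxy)methyl]-4-methoxy-6-(methoxymethoxy)phenol | COCOc1cc(OC)cc(CO[Si](C)(C)C(C)(C)C)c1O | intermediate
17 | carbon dioxide | O=C=O | starting material
18 | potassium 2-[(tert-butyldimethylsilyloxy)methyl]-4-methoxy-6-(methoxymethoxy)phenolate (not isolated) | COCOc1cc(OC)cc(CO[Si](C)(C)C(C)(C)C)c1[O-].[K+] | intermediate
19 | 3-(methoxymethoxy)-5-methylbenzyne (1,2-didehydro-3-(methoxymethoxy)-5-methylbenzene, not isolated) | COCOC1=CC(C)=CC#C1 | intermediate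
20 | [2-{2-[(tert-butyldimethylsilyloxy)methyl]-4-methoxy-6-(methoxymethoxy)phenoxy}-6-(methoxymethoxy)-4-methylphenyl]potassium (not isolated) | [K]c1c(OCOC)cc(C)cc1Oc1c(CO[Si](C)(C)C(C)(C)C)cc(OC)cc1OCOC | intermediate
21 | potassium 2-{2-[(tert-butyldimethylsilyloxy)methyl]-4-methoxy-6-(methoxymethoxy)phenoxy}-6-(methoxymethoxy)-4-methylbenzoate (not isolated) | [K+].[O-]C(=O)c1c(OCOC)cc(C)cc1Oc1c(CO[Si](C)(C)C(C)(C)C)cc(OC)cc1OCOC | intermediate
22 | 2-{2-[(tert-butyldimethylsilyloxy)methyl]-4-methoxy-6-(methoxymethoxy)phenoxy}-6-(methoxymethoxy)-4-methylbenzoic acid | O=C(O)c1c(OCOC)cc(C)cc1Oc1c(CO[Si](C)(C)C(C)(C)C)cc(OC)cc1OCOC | intermediate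
23 | methyl 2-{2-[(tert-butyldimethylsilyloxy)methyl]-4-methoxy-6-(methoxymethoxy)phenoxy}-6-(methoxymethoxy)-4-methylbenzoate | COC(=O)c1c(OCOC)cc(C)cc1Oc1c(CO[Si](C)(C)C(C)(C)C)cc(OC)cc1OCOC | intermediate
24 | methyl 2-hydroxy-6-[2-hydroxy-6-(hydroxymethyl)-4-methoxyphenoxy]-4-methylbenzoate | COC(=O)c1c(O)cc(C)cc1Oc1c(CO)cc(OC)cc1O | intermediate
25 | prenyl bromide (1-bromo-3-methylbut-2-ene) | CC(C)=CCBr | starting material
26 | methyl 2-[2-(hydroxymethyl)-4-methoxy-6-(3-methylbut-2-en-1-yloxy)phenoxy]-4-methyl-6-(3-methylbut-2-en-1-yloxy)benzoate (CNP0561346.0) | COC(=O)c1c(OCC=C(C)C)cc(C)cc1Oc1c(CO)cc(OC)cc1OCC=C(C)C | target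

## Step count and risk

Total: 13 steps (step 1 for the shared reagent 2, steps 2 to 5 to the silyl triflate 10, steps 6 to 9 to the phenol 16, steps 10 to 13 in common). Longest linear sequence: 9 steps (step 1, either branch, then steps 10 to 13); counted from the ring-bearing starting materials 3 or 11 it is 8 steps.

Steps least certain to work:

Step 10 (key step, the one step that carries the new-method label).
- What may go wrong: the phenoxide may be held by 17 as its aryl carbonate salt, which could add to the aryne through a carboxylate oxygen and then transfer the acyl group to the aryl anion, leading to an ester-linked isomer. The aryl anion may be protonated by traces of acid before carboxylation, which would give the two-component ether without the carboxyl group. The aryl anion or the product carboxylate may add to a second aryne, and the ether solvent may itself add to the aryne when little free phenoxide is present. Fluoride may slowly attack the benzylic silyl ether. All of these follow from the low selectivity of arynes and the reversible binding of 17 to oxygen anions.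
- Fallback with known chemistry, setting out from 5 and 16 and rejoining the route at 23: 5 is N-silylated and lithiated as in step 4, but the aryllithium is quenched with methyl chloroformate to give methyl 2-(methoxymethoxy)-4-methyl-6-[(propan-2-ylcarbamoyl)oxy]benzoate F1. DBU and Et2NH then free methyl 2-hydroxy-6-(methoxymethoxy)-4-methylbenzoate F2, and PhNTf2 in the same flask converts it into methyl 2-(methoxymethoxy)-4-methyl-6-{[(trifluoromethyl)sulfonyl]oxy}benzoate F3. Buchwald–Hartwig-type C–O coupling of F3 with 16 (Pd(OAc)2, tBuXPhos, K3PO4, toluene, 100 °C) should then give 23 directly. Here the ester is introduced by directed metalation before the ether is formed and the ether by cross-coupling, so no three-component event is needed.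

Step 8 (hydroxymethylation).
- What may go wrong: slow conversion, followed by condensation of the product with a second phenoxide to a methylene-bridged dimer, and air oxidation of the electron-rich phenoxide.
- Fallback from 14, rejoining at 15: MgCl2-mediated ortho-formylation (MgCl2, Et3N, paraformaldehyde, MeCN, reflux) should give 2-hydroxy-5-methoxy-3-(methoxymethoxy)benzaldehyde F4, which cannot condense further, and reduction with NaBH4 in MeOH at 0 °C gives 15.

Step 4 (directed silylation).
- What may go wrong: incomplete masking of the N–H, so that the base is consumed at nitrogen; migration of the carbamoyl group from oxygen to the lithiated carbon on warming; or loss of the acetal in the acidic wash.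
- Fallback from 4, rejoining at 9 and from there at 10: 4 is acylated with N,N-diethylcarbamoyl chloride (NaH, THF) to 3-(methoxymethoxy)-5-methylphenyl N,N-diethylcarbamate F5, which has no N–H. Treatment with s-BuLi/TMEDA at −78 °C and then TMSCl gives 3-(methoxymethoxy)-5-methyl-2-(trimethylsilyl)phenyl N,N-diethylcarbamate F6. LiAlH4 in THF reduces the carbamate away to give 9, now isolated, which is triflated with PhNTf2 and Cs2CO3 to 10.

Step 9 (selective silylation).
- What may go wrong: competing silylation of the phenolic oxygen, or silyl transfer between the two oxygens, which would leave a mixture.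
- Fallback from 15, rejoining at 16: exhaustive silylation (excess TBSCl, imidazole, DMF) to tert-butyl({2-[(tert-butyldimethylsilyloxy)methyl]-4-methoxy-6-(methoxymethoxy)phenoxy})dimethylsilane F7. The aryl silyl ether alone is then cleaved with K2CO3 in MeOH at rt, which leaves the alkyl silyl ether in place and returns 16.

Step 12 (global deprotection).
- What may go wrong: solvolysis at the benzylic carbon to a methyl ether, incomplete removal of the non-chelated ring B acetal, or acid-promoted ring closure between the ring B phenol and the ester.
- Fallback from 23, rejoining at 26: only the two phenolic acetals are removed with ZnBr2 and n-PrSH in CH2Cl2 at 0 °C, which should give methyl 2-{2-[(tert-butyldimethylsilyloxy)methyl]-6-hydroxy-4-methoxyphenoxy}-6-hydroxy-4-methylbenzoate F8 with the silyl ether intact. Alkylation with 25 and K2CO3 in acetone gives methyl 2-{2-[(tert-butyldimethylsilyloxy)methyl]-4-methoxy-6-(3-methylbut-2-en-1-yloxy)phenoxy}-4-methyl-6-(3-methylbut-2-en-1-yloxy)benzoate F9. Buffered fluoride (TBAF, AcOH, THF) then frees the benzylic alcohol to give 26, so the alcohol is never exposed to protic acid.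

## Further compounds

F1 | step 10 | methyl 2-(methoxymethoxy)-4-methyl-6-[(propan-2-ylcarbamoyl)oxy]benzoate | COC(=O)c1c(OCOC)cc(C)cc1OC(=O)NC(C)C
F2 | step 10 | methyl 2-hydroxy-6-(methoxymethoxy)-4-methylbenzoate | COC(=O)c1c(O)cc(C)cc1OCOC
F3 | step 10 | methyl 2-(methoxymethoxy)-4-methyl-6-{[(trifluoromethyl)sulfonyl]oxy}benzoate | COC(=O)c1c(OCOC)cc(C)cc1OS(=O)(=O)C(F)(F)F
F4 | step 8 | 2-hydroxy-5-methoxy-3-(methoxymethoxy)benzaldehyde | COCOc1cc(OC)cc(C=O)c1O
F5 | step 4 | 3-(methoxymethoxy)-5-methylphenyl N,N-diethylcarbamate | CCN(CC)C(=O)Oc1cc(C)cc(OCOC)c1
F6 | step 4 | 3-(methoxymethoxy)-5-methyl-2-(trimethylsilyl)phenyl N,N-diethylcarbamate | CCN(CC)C(=O)Oc1cc(C)cc(OCOC)c1[Si](C)(C)C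
F7 | step 9 | tert-butyl({2-[(tert-butyldimethylsilyloxy)methyl]-4-methoxy-6-(methoxymethoxy)phenoxy})dimethylsilane | COCOc1cc(OC)cc(CO[Si](C)(C)C(C)(C)C)c1O[Si](C)(C)C(C)(C)C
F8 | step 12 | methyl 2-{2-[(tert-butyldimethylsilyloxy)methyl]-6-hydroxy-4-methoxyphenoxy}-6-hydroxy-4-methylbenzoate | COC(=O)c1c(O)cc(C)cc1Oc1c(CO[Si](C)(C)C(C)(C)C)cc(OC)cc1O
F9 | step 12 | methyl 2-{2-[(tert-butyldimethylsilyloxy)methyl]-4-methoxy-6-(3-methylbut-2-en-1-yloxy)phenoxy}-4-methyl-6-(3-methylbut-2-en-1-yloxy)benzoate | COC(=O)c1c(OCC=C(C)C)cc(C)cc1Oc1c(CO[Si](C)(C)C(C)(C)C)cc(OC)cc1OCC=C(C)C
A1 | alternative 1 | methyl 3-{2-[(tert-butyldimethylsilyloxy)methyl]-4-methoxy-6-(3-methylbut-2-en-1-yloxy)phenoxy}prop-2-ynoate | COC(=O)C#COc1c(CO[Si](C)(C)C(C)(C)C)cc(OC)cc1OCC=C(C)C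
A2 | alternative 1 | 3-methyl-1,1-bis(trimethylsilyloxy)buta-1,3-diene | C=C(C)C=C(O[Si](C)(C)C)O[Si](C)(C)C
A3 | alternative 1 | methyl 2-{2-[(tert-butyldimethylsilyloxy)methyl]-4-methoxy-6-(3-methylbut-2-en-1-yloxy)phenoxy}-6-hydroxy-4-methylbenzoate | COC(=O)c1c(O)cc(C)cc1Oc1c(CO[Si](C)(C)C(C)(C)C)cc(OC)cc1OCC=C(C)C
A4 | alternative 2 | methyl 4-[2-(benzyloxy)-6-formyl-4-methoxyphenoxy]-6-methyl-2-oxo-2H-pyran-3-carboxylate | COC(=O)C1=C(Oc2c(C=O)cc(OC)cc2OCc2ccccc2)C=C(C)OC1=O
A5 | alternative 2 | 1,1-dimethoxyethene | C=C(OC)OC
A6 | alternative 2 | methyl 2-[2-(benzyloxy)-6-formyl-4-methoxyphenoxy]-6-methoxy-4-methylbenzoate | COC(=O)c1c(OC)cc(C)cc1Oc1c(C=O)cc(OC)cc1OCc1ccccc1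
A7 | alternative 3 | 3-{2-[(tert-butyldimethylsilyloxy)methyl]-4-methoxy-6-(3-methylbut-2-en-1-yloxy)phenoxy}-5-methylphenyl methyl carbonate | COC(=O)Oc1cc(C)cc(Oc2c(CO[Si](C)(C)C(C)(C)C)cc(OC)cc2OCC=C(C)C)c1
A8 | alternative 3 | methyl 2-{2-[(tert-butyldimethylsilyloxy)methyl]-4-methoxy-6-(3-methylbut-2-en-1-yloxy)phenoxy}-4-methyl-6-(3-methylbut-2-en-1-yloxy)benzoate | COC(=O)c1c(OCC=C(C)C)cc(C)cc1Oc1c(CO[Si](C)(C)C(C)(C)C)cc(OC)cc1OCC=C(C)C
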